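The route rests on cutting ring A between C2 and C3 (ring A: C1 bearing the exocyclic methylene, C2, C3, C4–Br, C5 gem-dimethyl, C6 spiro; ring B: C6–C11, C9 bearing Me/Cl, C10 bearing Br). C1 is carried as a ketone that can enolise only toward C2 because C6 is quaternary, and C3 is a primary carbon next to the C4 bromide. In one operation the enolate carbon displaces a sulfonate at C3 and closes ring A with both quaternary carbons and the C4 stereocentre already present. The precursor is a methyl ketone on C6 of a ketal-protected, still symmetric ring B, carrying a CMe2–CHBr–CH2OTs chain.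

Key step: step 6

Assumption: the sense of induction of the Schiff base ligand (step 1) and of the lithium amide (step 9) is assigned by analogy with simple model substrates; if either gives the opposite sense, its mirror-image form is used without other change.

Locants in the names of the spiro compounds 10–19 follow the numbering given above.

Step 1
Reactants: 1 prenol (3-methylbut-2-en-1-ol)
Product: 2 (R)-2-bromo-3-chloro-3-methylbutan-1-ol
Conditions: NBS, ClTi(OiPr)3, chiral tridentate Schiff base ligand (salicylaldimine of a tert-leucine-derived diaryl amino alcohol, cat.), hexanes, −20 °C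
Reagents that add atoms: N-bromosuccinimide, O=C1CCC(=O)N1Br; chlorotitanium triisopropoxide, CC(C)O[Ti](Cl)(OC(C)C)OC(C)C
Why: Titanium-mediated catalytic enantioselective bromochlorination of an allylic alcohol, in which the ligand-bound titanium alkoxide controls the face of bromonium formation and chloride opens it anti at the tertiary carbon, so the C–Br stereocentre (later C4) is set as R by the ligand.

Step 2
Reactants: 2 (R)-2-bromo-3-chloro-3-methylbutan-1-ol
Product: 3 (R)-2-bromo-3-chloro-3-methylbutyl 4-methylbenzenesulfonate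
Conditions: TsCl, Et3N, DMAP (cat.), CH2Cl2, 0 °C
Reagents that add atoms: 4-methylbenzenesulfonyl chloride, Cc1ccc(cc1)S(=O)(=O)Cl
Why: Sulfonylation of a primary alcohol under amine base, which is too weak at 0 °C to close the bromohydrin to an epoxide and leaves the stereocentre untouched.

Step 3
Reactants: 4 ethyl 1,4-dioxaspiro[4.5]decane-8-carboxylate
Product: 6 1-(1,4-dioxaspiro[4.5]decan-8-yl)ethan-1-one, via Weinreb amide 5 (not isolated)
Conditions: MeNHOMe·HCl, iPrMgCl, THF, −20 °C; then MeMgBr, 0 °C; aq. NH4Cl
Reagents that add atoms: methylmagnesium bromide, C[Mg]Br; N,O-dimethylhydroxylamine hydrochloride, CNOC.Cl (its atoms stay only in 5)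
Why: One-pot Weinreb ketone synthesis, in which the magnesium amide converts the ester into the N-methoxy-N-methylamide and the chelated adduct of MeMgBr stops at the ketone stage while the ketal is inert to Grignard reagents.

Step 4
Reactants: 6 1-(1,4-dioxaspiro[4.5]decan-8-yl)ethan-1-one
Product: 7 trimethyl{[1-(1,4-dioxaspiro[4.5]decan-8-ylidene)ethyl]oxy}silane (tetrasubstituted silyl enol ether)
Conditions: Me3SiCl, Et3N, DMF, 120 °C
Reagents that add atoms: chlorotrimethylsilane, C[Si](C)(C)Cl
Why: Equilibrating (thermodynamic) silylation of a ketone should favour the more substituted enol ether, which has no E/Z issue because the ring is symmetric; any terminal isomer is removed by distillation.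

Step 5
Reactants: 7 trimethyl{[1-(1,4-dioxaspiro[4.5]decan-8-ylidene)ethyl]oxy}silane; 3 (R)-2-bromo-3-chloro-3-methylbutyl 4-methylbenzenesulfonate
Product: 8 (S)-3-(8-acetyl-1,4-dioxaspiro[4.5]decan-8-yl)-2-bromo-3-methylbutyl 4-methylbenzenesulfonate
Conditions: AgOSO2CF3 (1.1 equiv), 2,6-di-tert-butyl-4-methylpyridine, CH2Cl2, −78 → −40 °C
Reagents that add atoms: none
Why: Lewis-acid-promoted SN1 α-tert-alkylation of a silyl enol ether by a tertiary halide, in which Ag+ removes the tertiary chloride with anchimeric help from bromine and the enol ether carbon opens the bromonium ion at its tertiary carbon to join C5 to C6; the C–Br carbon is never a free cation and keeps its configuration (R becomes S only through the priority rules).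

Step 6
Reactants: 8 (S)-3-(8-acetyl-1,4-dioxaspiro[4.5]decan-8-yl)-2-bromo-3-methylbutyl 4-methylbenzenesulfonate
Product: 10 (4R)-4-bromo-9,9-(ethylenedioxy)-5,5-dimethylspiro[5.5]undecan-1-one, via lithium enolate 9 (not isolated)
Conditions: LiN(SiMe3)2 (1.05 equiv), THF, −78 °C, then −78 → 23 °C; cold aq. NH4Cl
Reagents that add atoms: none
Why: LiN(SiMe3)2 deprotonates the acetyl methyl group, the only enolisable position because C6 is quaternary, and on warming the enolate carbon C2 attacks the primary carbon C3 from the side opposite the sulfonate (SN2) to form C2–C3. The closest known reaction type is the intramolecular C-alkylation of a ketone enolate by an alkyl sulfonate. Ring A closes in the 6-(enolendo)-exo-tet mode, which is stereoelectronically allowed for six-membered rings. No stereocentre is created: C4 is a spectator and C6 stays non-stereogenic because ring B is still symmetric. The step needs C- over O-alkylation and attack at C3 rather than C4; the tightly paired lithium enolate in THF disfavours O-alkylation, and the C4 bromide is secondary, neopentyl-type and would need a five-membered enolendo closure. One equivalent of base and a cold quench keep the product ketone from enolising toward the C4 bromide.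

Step 7
Reactants: 10 (4R)-4-bromo-9,9-(ethylenedioxy)-5,5-dimethylspiro[5.5]undecan-1-one
Product: 11 (4R)-4-bromo-9,9-(ethylenedioxy)-5,5-dimethyl-1-methylidenespiro[5.5]undecane
Conditions: Cp2TiMe2, toluene–THF, 70 °C, dark
Reagents that add atoms: dimethyltitanocene, [CH3-].[CH3-].[Ti+4].c1cc[cH-]c1.c1cc[cH-]c1
Why: Petasis methylenation, in which the thermally generated titanium methylidene olefinates hindered, enolisable ketones without base, so the C1 carbonyl beside the quaternary C6 is converted without enolisation toward the C4 bromide and without touching the ketal.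

Step 8
Reactants: 11 (4R)-4-bromo-9,9-(ethylenedioxy)-5,5-dimethyl-1-methylidenespiro[5.5]undecane
Product: 12 (4R)-4-bromo-5,5-dimethyl-1-methylidenespiro[5.5]undecan-9-one
Conditions: PPTS, acetone–H2O, 50 °C
Reagents that add atoms: water, O
Why: Mild acid-catalysed ketal hydrolysis frees the C9 ketone, the weakly acidic pyridinium salt being chosen so that the exocyclic alkene does not migrate into ring A.

Step 9
Reactants: 12 (4R)-4-bromo-5,5-dimethyl-1-methylidenespiro[5.5]undecan-9-one
Product: 14 (4R,6R)-4-bromo-5,5-dimethyl-1-methylidenespiro[5.5]undec-9-en-9-yl trifluoromethanesulfonate, via lithium enolate 13 (not isolated)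
Conditions: (S,S)-bis(1-phenylethyl)amine, n-BuLi, LiCl, THF, −78 °C; then N-(5-chloropyridin-2-yl)bis(trifluoromethanesulfonyl)imide, −78 → 0 °C
Reagents that add atoms: N-(5-chloropyridin-2-yl)bis(trifluoromethanesulfonyl)imide, O=S(=O)(N(c1ccc(Cl)cn1)S(=O)(=O)C(F)(F)F)C(F)(F)F
Why: Group-selective deprotonation by a C2-symmetric chiral lithium amide, applied here to two diastereotopic α-methylene groups, in which the (S,S)-base is expected to remove the axial proton at C10 of the ring B chair that holds the bulkier C5 equatorial; O-triflation of the enolate fixes the C9=C10 double bond and makes C6 a stereocentre (R) under reagent control.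

Step 10
Reactants: 14 (4R,6R)-4-bromo-5,5-dimethyl-1-methylidenespiro[5.5]undec-9-en-9-yl trifluoromethanesulfonate
Product: 15 (4R,6R)-4-bromo-5,5,9-trimethyl-1-methylidenespiro[5.5]undec-9-ene
Conditions: Pd(PPh3)4 (cat.), MeZnCl, THF, 23 → 50 °C
Reagents that add atoms: chloro(methyl)zinc, C[Zn]Cl
Why: Negishi cross-coupling of an alkenyl triflate, in which zerovalent palladium inserts into the C(sp2)–O bond far faster than into the hindered secondary alkyl bromide, so the methyl group is installed without touching any stereocentre.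

Step 11
Reactants: 15 (4R,6R)-4-bromo-5,5,9-trimethyl-1-methylidenespiro[5.5]undec-9-ene
Product: 16 (4R,6R,9S,10R)-4-bromo-9,10-epoxy-5,5,9-trimethyl-1-methylidenespiro[5.5]undecane (epoxide oxygen on the ring B face that carries C5)
Conditions: mCPBA (1.0 equiv), CH2Cl2, −20 → 0 °C; aq. NaHCO3/Na2S2O3 work-up
Reagents that add atoms: 3-chloroperoxybenzoic acid, OOC(=O)c1cccc(Cl)c1
Why: Prilezhaev epoxidation, in which the trisubstituted C9=C10 olefin is more electron-rich and less shielded than the exocyclic alkene beside the quaternary C6 and reacts first; attack is expected on the ring B face anti to the pseudoaxial C1, which sets C9 (S) and C10 (R) by substrate control.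

Step 12
Reactants: 16 (4R,6R,9S,10R)-4-bromo-9,10-epoxy-5,5,9-trimethyl-1-methylidenespiro[5.5]undecane
Product: 17 (4R,6R,9R,10R)-4-bromo-9-chloro-5,5,9-trimethyl-1-methylidenespiro[5.5]undecan-10-ol
Conditions: HCl (1 M in Et2O, 1.1 equiv), CH2Cl2, −78 → −30 °C; aq. NaHCO3 quench
Reagents that add atoms: hydrogen chloride, Cl
Why: Acid-mediated opening of a trisubstituted epoxide by chloride at the tertiary carbon (borderline SN2, Markovnikov regiochemistry) inverts C9 and gives the trans chlorohydrin with chlorine on the C1 face, while low temperature and one equivalent of HCl spare the exocyclic alkene.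

Step 13
Reactants: 17 (4R,6R,9R,10R)-4-bromo-9-chloro-5,5,9-trimethyl-1-methylidenespiro[5.5]undecan-10-ol
Product: 19 (4R,6R,9R,10S)-4,10-dibromo-9-chloro-5,5,9-trimethyl-1-methylidenespiro[5.5]undecane, via secondary triflate 18 (not isolated)
Conditions: (CF3SO2)2O, pyridine, CH2Cl2, −40 °C; then n-Bu4NBr, toluene, −40 → 0 °C
Reagents that add atoms: tetrabutylammonium bromide, [Br-].CCCC[N+](CCCC)(CCCC)CCCC; trifluoromethanesulfonic anhydride, O=S(=O)(OS(=O)(=O)C(F)(F)F)C(F)(F)F (its atoms stay only in 18)
Why: Activation of the C10 alcohol as its triflate and SN2 displacement by bromide with inversion should place bromine cis to the C9 chlorine (C10 becomes S), the weakly ionising medium and the inductive effect of the β-chlorine being relied on to hold back ionisation.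

Compound list
1 | prenol (3-methylbut-2-en-1-ol) | CC(C)=CCO | starting material
2 | (R)-2-bromo-3-chloro-3-methylbutan-1-ol | CC(C)(Cl)[C@H](Br)CO | intermediate
3 | (R)-2-bromo-3-chloro-3-methylbutyl 4-methylbenzenesulfonate | CC(C)(Cl)[C@H](Br)COS(=O)(=O)c1ccc(C)cc1 | intermediate
4 | ethyl 1,4-dioxaspiro[4.5]decane-8-carboxylate | CCOC(=O)C1CCC2(CC1)OCCO2 | starting material
5 | N-methoxy-N-methyl-1,4-dioxaspiro[4.5]decane-8-carboxamide (Weinreb amide) | CON(C)C(=O)C1CCC2(CC1)OCCO2 | intermediate
6 | 1-(1,4-dioxaspiro[4.5]decan-8-yl)ethan-1-one | CC(=O)C1CCC2(CC1)OCCO2 | intermediate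
7 | trimethyl{[1-(1,4-dioxaspiro[4.5]decan-8-ylidene)ethyl]oxy}silane | CC(O[Si](C)(C)C)=C1CCC2(CC1)OCCO2 | intermediate
8 | (S)-3-(8-acetyl-1,4-dioxaspiro[4.5]decan-8-yl)-2-bromo-3-methylbutyl 4-methylbenzenesulfonate | CC(=O)C1(CCC2(CC1)OCCO2)C(C)(C)[C@H](Br)COS(=O)(=O)c1ccc(C)cc1 | intermediate
9 | lithium enolate of 8 (enolate at the acetyl group) | [Li+].C=C([O-])C1(CCC2(CC1)OCCO2)C(C)(C)[C@H](Br)COS(=O)(=O)c1ccc(C)cc1 | intermediate
10 | (4R)-4-bromo-9,9-(ethylenedioxy)-5,5-dimethylspiro[5.5]undecan-1-one | O=C1CC[C@@H](Br)C(C)(C)C12CCC3(CC2)OCCO3 | intermediate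
11 | (4R)-4-bromo-9,9-(ethylenedioxy)-5,5-dimethyl-1-methylidenespiro[5.5]undecane | C=C1CC[C@@H](Br)C(C)(C)C12CCC3(CC2)OCCO3 | intermediate
12 | (4R)-4-bromo-5,5-dimethyl-1-methylidenespiro[5.5]undecan-9-one | C=C1CC[C@@H](Br)C(C)(C)C12CCC(=O)CC2 | intermediate
13 | lithium (4R,6R)-4-bromo-5,5-dimethyl-1-methylidenespiro[5.5]undec-9-en-9-olate | [Li+].C=C1CC[C@@H](Br)C(C)(C)[C@@]12CCC([O-])=CC2 | intermediate
14 | (4R,6R)-4-bromo-5,5-dimethyl-1-methylidenespiro[5.5]undec-9-en-9-yl trifluoromethanesulfonate | C=C1CC[C@@H](Br)C(C)(C)[C@@]12CCC(OS(=O)(=O)C(F)(F)F)=CC2 | intermediate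
15 | (4R,6R)-4-bromo-5,5,9-trimethyl-1-methylidenespiro[5.5]undec-9-ene | C=C1CC[C@@H](Br)C(C)(C)[C@@]12CCC(C)=CC2 | intermediate
16 | (4R,6R,9S,10R)-4-bromo-9,10-epoxy-5,5,9-trimethyl-1-methylidenespiro[5.5]undecane | C=C1CC[C@@H](Br)C(C)(C)[C@@]12CC[C@]3(C)O[C@@H]3C2 | intermediate
17 | (4R,6R,9R,10R)-4-bromo-9-chloro-5,5,9-trimethyl-1-methylidenespiro[5.5]undecan-10-ol | C=C1CC[C@@H](Br)C(C)(C)[C@@]12CC[C@@](C)(Cl)[C@H](O)C2 | intermediate
18 | (4R,6R,9R,10R)-4-bromo-9-chloro-5,5,9-trimethyl-1-methylidenespiro[5.5]undecan-10-yl trifluoromethanesulfonate | C=C1CC[C@@H](Br)C(C)(C)[C@@]12CC[C@@](C)(Cl)[C@H](OS(=O)(=O)C(F)(F)F)C2 | intermediate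
19 | (4R,6R,9R,10S)-4,10-dibromo-9-chloro-5,5,9-trimethyl-1-methylidenespiro[5.5]undecane | C=C1CC[C@@H](Br)C(C)(C)[C@@]12CC[C@@](C)(Cl)[C@@H](Br)C2 | target

Total step count: 13. Longest linear sequence: 11 steps (from 1 through steps 1, 2 and 5–13, or from 4 through steps 3–13).

Steps most likely to fail

Step 5. The bromonium ion may pass Br+ to the electron-rich enol ether, or the silyl triflate released may activate the ketal, before the congested C5–C6 bond forms; olefin-mediated Br+ transfer would also erode the configuration at the bromine-bearing carbon. The fallback makes the capture intramolecular; it sets out from 2 and 4 and returns at 8. Saponification of 4 (LiOH, THF–H2O) gives 1,4-dioxaspiro[4.5]decane-8-carboxylic acid F1, which is esterified with 2 (EDC·HCl, DMAP) to (R)-2-bromo-3-chloro-3-methylbutyl 1,4-dioxaspiro[4.5]decane-8-carboxylate F2. LiN(iPr)2/Me3SiCl at −78 °C converts this ester into its trimethylsilyl ketene acetal F3, a regiochemically unambiguous and more nucleophilic partner. AgOSO2CF3 then triggers a 6-endo capture of the tethered bromonium ion by the ketene acetal carbon to give (4S)-4-bromo-9,9-(ethylenedioxy)-5,5-dimethyl-2-oxaspiro[5.5]undecan-1-one F4. One equivalent of MeLi at −78 °C opens the lactone to (S)-1-[8-(3-bromo-4-hydroxy-2-methylbutan-2-yl)-1,4-dioxaspiro[4.5]decan-8-yl]ethan-1-one F5, and tosylation (TsCl, pyridine) gives 8.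

Step 13. Backside attack at C10 is slowed by the fully substituted C9 and the spiro centre, so ionisation with participation of the anti chlorine (1,2-chlorine shift) or elimination may outrun substitution. The fallback replaces the epoxide sequence by a selenium-mediated syn-bromochlorination; it sets out from 15 and returns at 19. PhSeCl (CH2Cl2, 23 °C, equilibrating conditions) adds anti and in the Markovnikov sense to C9=C10, selenium on the face anti to C1, to give (4R,6R,9R,10R)-4-bromo-9-chloro-5,5,9-trimethyl-1-methylidene-10-(phenylselanyl)spiro[5.5]undecane F6. One equivalent of Br2 at −78 °C oxidises selenium faster than it adds to the exocyclic alkene and gives the dibromo(phenyl)selenurane F7, whose selenium group is a much better nucleofuge than a sulfonate. Bromide then displaces it at C10 with inversion to give 19.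

Step 9. The base may discriminate poorly between the two diastereotopic α-methylene arms, or the inherent bias of the substrate may oppose it, so that both spiro configurations form. The fallback gives up reagent control and relies on separation; it sets out from 12 and returns at 14. Deprotonation with achiral LiN(SiMe3)2 and triflation with the same imide gives 14 together with its C6 epimer, (4R,6S)-4-bromo-5,5-dimethyl-1-methylidenespiro[5.5]undec-9-en-9-yl trifluoromethanesulfonate F8. Because C4 is fixed the two are diastereomers, and 14 is isolated by chromatography.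

Further compounds
F1 | step 5 | 1,4-dioxaspiro[4.5]decane-8-carboxylic acid | OC(=O)C1CCC2(CC1)OCCO2
F2 | step 5 | (R)-2-bromo-3-chloro-3-methylbutyl 1,4-dioxaspiro[4.5]decane-8-carboxylate | CC(C)(Cl)[C@H](Br)COC(=O)C1CCC2(CC1)OCCO2
F3 | step 5 | trimethylsilyl ketene acetal of F2 | CC(C)(Cl)[C@H](Br)COC(O[Si](C)(C)C)=C1CCC2(CC1)OCCO2
F4 | step 5 | (4S)-4-bromo-9,9-(ethylenedioxy)-5,5-dimethyl-2-oxaspiro[5.5]undecan-1-one | O=C1OC[C@@H](Br)C(C)(C)C12CCC3(CC2)OCCO3
F5 | step 5 | (S)-1-[8-(3-bromo-4-hydroxy-2-methylbutan-2-yl)-1,4-dioxaspiro[4.5]decan-8-yl]ethan-1-one | CC(=O)C1(CCC2(CC1)OCCO2)C(C)(C)[C@H](Br)CO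
F6 | step 13 | (4R,6R,9R,10R)-4-bromo-9-chloro-5,5,9-trimethyl-1-methylidene-10-(phenylselanyl)spiro[5.5]undecane | C=C1CC[C@@H](Br)C(C)(C)[C@@]12CC[C@@](C)(Cl)[C@H]([Se]c1ccccc1)C2
F7 | step 13 | dibromo(phenyl)selenurane of F6 | C=C1CC[C@@H](Br)C(C)(C)[C@@]12CC[C@@](C)(Cl)[C@H]([Se](Br)(Br)c1ccccc1)C2
F8 | step 9 | (4R,6S)-4-bromo-5,5-dimethyl-1-methylidenespiro[5.5]undec-9-en-9-yl trifluoromethanesulfonate | C=C1CC[C@@H](Br)C(C)(C)[C@]12CCC(OS(=O)(=O)C(F)(F)F)=CC2
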